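**Retrosynthetic overview**

1. Target 17 is the para-quinone methide of a 3-arylbenzofuran-2-one (O1, C2 lactone carbonyl, C3 aryl, C3a, C4 phenyl, C5 methoxy, C6 ketone, C7 phenyl, C7a). It is traced back through O5-methylation of hydroxy-quinone methide 16, dehydrogenation of catechol lactone 15 and demethylation of trimethyl ether 14.
2. The structural feature used: the lactone carbonyl C2 is bonded both to O1 (on C7a of ring A) and to the doubly benzylic C3 (on C3a, ortho to C7a). C2 is therefore first attached to O7a as a diethylcarbamate and then moved to C3 (C2–C3 bond); O1–C2 recloses to give lactone ring B.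
3. The carbamate 11 comes from phenol 9 by O-carbamoylation. Phenol 9 comes from phenol 7 by Friedel–Crafts benzylation with 4-methoxybenzyl alcohol at the only free position of ring A.
4. Phenol 7 comes from 1,4-dibromo-2,3-dimethoxybenzene by double Suzuki coupling, monobromination para to a methoxy group and exchange of bromine for hydroxyl.
5. Ring order: ring A is bought with 1, ring B is closed in step 6, and the quinonoid oxidation level is set last.

Key step: step 6

Remark: the target has no stereocentre. C3 of 13, 14 and 15 is a racemic centre that becomes sp2 in step 8, so no stereocontrol is planned.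

**Route**

Step 1
Reactants: 1 1,4-dibromo-2,3-dimethoxybenzene; 2 phenylboronic acid
Product: 3 2,3-dimethoxy-1,4-diphenylbenzene
Conditions: 2 (2.4 equiv), Pd(PPh3)4 (5 mol %), K2CO3, toluene/EtOH/H2O, 90 °C
Reagents that add atoms: none
Why: Double Suzuki–Miyaura coupling; the two C–Br bonds of 1 are equivalent and aryl bromides next to a methoxy group couple readily under zerovalent palladium catalysis.

Step 2
Reactants: 3 2,3-dimethoxy-1,4-diphenylbenzene
Product: 4 1-bromo-3,4-dimethoxy-2,5-diphenylbenzene
Conditions: NBS (1.05 equiv), MeCN, 0 °C to rt, dark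
Reagents that add atoms: N-bromosuccinimide, O=C1CCC(=O)N1Br
Why: Electrophilic aromatic bromination; the two open positions of the central ring are each para to a methoxy group and far more nucleophilic than the unactivated outer phenyl rings, and the first bromine deactivates the ring against a second.

Step 3
Reactants: 4 1-bromo-3,4-dimethoxy-2,5-diphenylbenzene
Product: 7 3,4-dimethoxy-2,5-diphenylphenol, via aryllithium 5 (not isolated), via dimethyl arylboronate 6 (not isolated)
Conditions: n-BuLi (1.1 equiv), THF, −78 °C; B(OMe)3, −78 °C to rt; then AcOH, 30% aq. H2O2, 0 °C to rt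
Reagents that add atoms: hydrogen peroxide, OO
Why: Bromine–lithium exchange, borylation and peroxide-induced 1,2-shift of the aryl group from boron to oxygen (oxidation of an arylboronate) turn C–Br into C–OH without touching the methyl ethers.

Step 4
Reactants: 7 3,4-dimethoxy-2,5-diphenylphenol; 8 4-methoxybenzyl alcohol
Product: 9 4,5-dimethoxy-2-(4-methoxybenzyl)-3,6-diphenylphenol
Conditions: 8 (1.05 equiv, slow addition), TsOH·H2O (10 mol %), (CF3)2CHOH/CH2Cl2, rt
Reagents that add atoms: none
Why: Friedel–Crafts benzylation; the acid ionises 8 to the 4-methoxybenzyl cation, which attacks the single free carbon of ring A, ortho to the hydroxyl and para to a methoxy group and therefore the most nucleophilic arene position present.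

Step 5
Reactants: 9 4,5-dimethoxy-2-(4-methoxybenzyl)-3,6-diphenylphenol; 10 N,N-diethylcarbamoyl chloride
Product: 11 4,5-dimethoxy-2-(4-methoxybenzyl)-3,6-diphenylphenyl N,N-diethylcarbamate
Conditions: NaH (1.3 equiv), THF/DMF, 0 °C; then 10 (1.5 equiv), 60 °C
Reagents that add atoms: none
Why: O-Acylation of a preformed sodium phenoxide by a carbamoyl chloride; the phenol is flanked on both sides, so the phenoxide and gentle heating are used.

Step 6
Reactants: 11 4,5-dimethoxy-2-(4-methoxybenzyl)-3,6-diphenylphenyl N,N-diethylcarbamate
Product: 14 5,6-dimethoxy-3-(4-methoxyphenyl)-4,7-diphenylbenzofuran-2(3H)-one (racemic at C3), via benzylic organolithium 12 (not isolated), via hydroxy amide 13 (not isolated)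
Conditions: LiN(iPr)2 (2.5 equiv), THF, −78 °C to rt; then AcOH, THF removed, AcOH reflux
Reagents that add atoms: none
Why: LiN(iPr)2 is held by the carbamate carbonyl and removes a proton from the diarylmethane carbon (future C3) to give 12, whose carbanion adds to the carbamoyl carbon through a five-membered cyclic tetrahedral alkoxide that collapses with expulsion of the O7a phenoxide, so that the C2–C3 bond is made and the second equivalent of base holds the amide as its enolate. This is the anionic homo-Fries rearrangement (lateral metalation with 1,4 oxygen-to-carbon carbamoyl shift) known for ortho-alkylaryl carbamates, followed by the known acid lactonisation of ortho-hydroxyarylacetamides. In hot acetic acid the freed O7a hydroxyl of 13 attacks the amide carbonyl in a 5-exo-trig acyl substitution and diethylamine leaves as its acetate, which closes lactone ring B. C3 becomes a stereocentre but is formed racemic on protonation, which does not matter because C3 is sp2 in the target. The step needs deprotonation at the benzylic carbon and not at an ortho position of the C7 phenyl ring (remote metalation would lead to a dibenzopyranone); the much higher acidity of the doubly benzylic hydrogen next to the carbamate and the low temperature should secure this, and ring A carries no hydrogen, so the ordinary ortho-Fries shift is excluded.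

Step 7
Reactants: 14 5,6-dimethoxy-3-(4-methoxyphenyl)-4,7-diphenylbenzofuran-2(3H)-one
Product: 15 5,6-dihydroxy-3-(4-hydroxyphenyl)-4,7-diphenylbenzofuran-2(3H)-one (racemic at C3)
Conditions: BBr3 (6 equiv), CH2Cl2, −78 °C to rt, argon; then H2O, 0 °C; crude taken on without exposure to air
Reagents that add atoms: none
Why: Lewis-acid cleavage of aryl methyl ethers; BBr3 complexes each ether oxygen and bromide removes the methyl group by SN2 attack, while the aryl lactone, should it open, recloses during the acidic aqueous work-up.

Step 8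
Reactants: 15 5,6-dihydroxy-3-(4-hydroxyphenyl)-4,7-diphenylbenzofuran-2(3H)-one
Product: 16 5-hydroxy-3-(4-hydroxyphenyl)-4,7-diphenylbenzofuran-2,6-dione (xylerythrin)
Conditions: DDQ (1.05 equiv), 1,4-dioxane, rt
Reagents that add atoms: none
Why: Quinone dehydrogenation of a catechol; the ortho-quinone first formed should tautomerise by shift of the acidic C3 hydrogen to O5 into the fully conjugated para-quinone methide (C3=C3a, C4=C5, C7=C7a, C6=O), in which the former stereocentre is planar.

Step 9
Reactants: 16 5-hydroxy-3-(4-hydroxyphenyl)-4,7-diphenylbenzofuran-2,6-dione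
Product: 17 3-(4-hydroxyphenyl)-5-methoxy-4,7-diphenylbenzofuran-2,6-dione (target)
Conditions: TMSCHN2 (1.05 equiv, hexanes), toluene/MeOH, 0 °C
Reagents that add atoms: trimethylsilyldiazomethane, C[Si](C)(C)C=[N+]=[N-]
Why: O-Methylation of an acidic hydroxyl by a diazoalkane; the 5-hydroxyl is an enol conjugated through C4, C3a and C3 with the lactone carbonyl and lies beside the C6 ketone, so it is expected to protonate the reagent faster than the 4'-phenol, and one equivalent at low temperature should stop at the mono-ether (the fully substituted ring alkenes do not invite dipolar cycloaddition).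

**Compound list**

1 | 1,4-dibromo-2,3-dimethoxybenzene | COc1c(Br)ccc(Br)c1OC | starting material
2 | phenylboronic acid | OB(O)c1ccccc1 | starting material
3 | 2,3-dimethoxy-1,4-diphenylbenzene | COc1c(-c2ccccc2)ccc(-c2ccccc2)c1OC | intermediate
4 | 1-bromo-3,4-dimethoxy-2,5-diphenylbenzene | COc1c(OC)c(-c2ccccc2)c(Br)cc1-c1ccccc1 | intermediate
5 | (3,4-dimethoxy-2,5-diphenylphenyl)lithium, formed in the flask | COc1c(OC)c(-c2ccccc2)c([Li])cc1-c1ccccc1 | intermediate
6 | dimethyl (3,4-dimethoxy-2,5-diphenylphenyl)boronate, formed in the flask | COB(OC)c1cc(-c2ccccc2)c(OC)c(OC)c1-c1ccccc1 | intermediate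
7 | 3,4-dimethoxy-2,5-diphenylphenol | Oc1cc(-c2ccccc2)c(OC)c(OC)c1-c1ccccc1 | intermediate
8 | 4-methoxybenzyl alcohol | COc1ccc(CO)cc1 | starting material
9 | 4,5-dimethoxy-2-(4-methoxybenzyl)-3,6-diphenylphenol | COc1ccc(Cc2c(O)c(-c3ccccc3)c(OC)c(OC)c2-c2ccccc2)cc1 | intermediate
10 | N,N-diethylcarbamoyl chloride | CCN(CC)C(=O)Cl | starting material
11 | 4,5-dimethoxy-2-(4-methoxybenzyl)-3,6-diphenylphenyl N,N-diethylcarbamate | CCN(CC)C(=O)Oc1c(Cc2ccc(OC)cc2)c(-c2ccccc2)c(OC)c(OC)c1-c1ccccc1 | intermediate
12 | [2-(diethylcarbamoyloxy)-4,5-dimethoxy-3,6-diphenylphenyl](4-methoxyphenyl)methyllithium, formed in the flask | CCN(CC)C(=O)Oc1c(C([Li])c2ccc(OC)cc2)c(-c2ccccc2)c(OC)c(OC)c1-c1ccccc1 | intermediate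
13 | N,N-diethyl-2-(2-hydroxy-4,5-dimethoxy-3,6-diphenylphenyl)-2-(4-methoxyphenyl)acetamide (racemic), formed in the flask | CCN(CC)C(=O)C(c1ccc(OC)cc1)c1c(O)c(-c2ccccc2)c(OC)c(OC)c1-c1ccccc1 | intermediate
14 | 5,6-dimethoxy-3-(4-methoxyphenyl)-4,7-diphenylbenzofuran-2(3H)-one (racemic) | COc1ccc(C2C(=O)Oc3c(-c4ccccc4)c(OC)c(OC)c(-c4ccccc4)c32)cc1 | intermediate
15 | 5,6-dihydroxy-3-(4-hydroxyphenyl)-4,7-diphenylbenzofuran-2(3H)-one (racemic) | Oc1ccc(C2C(=O)Oc3c(-c4ccccc4)c(O)c(O)c(-c4ccccc4)c32)cc1 | intermediate
16 | 5-hydroxy-3-(4-hydroxyphenyl)-4,7-diphenylbenzofuran-2,6-dione (xylerythrin) | OC1=C(c2ccccc2)C2=C(c3ccc(O)cc3)C(=O)OC2=C(c2ccccc2)C1=O | intermediate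
17 | 3-(4-hydroxyphenyl)-5-methoxy-4,7-diphenylbenzofuran-2,6-dione | COC1=C(c2ccccc2)C2=C(c3ccc(O)cc3)C(=O)OC2=C(c2ccccc2)C1=O | target

**Step count**

Total step count: 9. Longest linear sequence: 9 steps (1 to 17).

**Steps most likely to fail, with fallbacks**

Step 6. The base may metalate an ortho position of the C7 phenyl ring instead of the benzylic carbon, the carbamoyl transfer may stall, or the hindered tertiary amide may lactonise slowly. The fallback abandons the carbamoyl shift and sets out from phenol 7. Heating 7 with 4-methoxymandelic acid and TsOH in 1,2-dichloroethane with removal of water should alkylate the only free position of ring A with the benzylic cation. This gives 2-(2-hydroxy-4,5-dimethoxy-3,6-diphenylphenyl)-2-(4-methoxyphenyl)acetic acid F1, which lactonises under the same conditions (the classical phenol–mandelic acid route to 3-arylbenzofuran-2(3H)-ones). The fallback comes back to the route at 14.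

Step 9. The diazoalkane may also methylate the 4'-hydroxyl, so that site selectivity is poor or the reaction runs on to the dimethyl ether. The fallback replaces acidity-based selection by steric protection and sets out from 16. TIPSCl and imidazole in DMF should silylate the unhindered 4'-hydroxyl, to give 5-hydroxy-4,7-diphenyl-3-[4-(triisopropylsilyloxy)phenyl]benzofuran-2,6-dione F2. Any silyl enol ether formed at the flanked O5 is labile and would be removed by brief K2CO3/MeOH treatment. Excess trimethylsilyldiazomethane in toluene/MeOH then methylates the only free hydroxyl, to give 5-methoxy-4,7-diphenyl-3-[4-(triisopropylsilyloxy)phenyl]benzofuran-2,6-dione F3. HF·pyridine in THF removes the silyl group, and the fallback comes back to the route at 17.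

Step 4. The benzyl cation may be consumed by self-condensation of the alcohol or by further benzylation of the anisyl ring of the product, instead of attacking the crowded ring-A carbon. The fallback builds the benzyl group stepwise and sets out from 7. Ortho-specific formylation (MgCl2, Et3N, paraformaldehyde, MeCN, reflux) should give 2-hydroxy-4,5-dimethoxy-3,6-diphenylbenzaldehyde F4. Addition of 4-MeOC6H4MgBr (2.5 equiv, THF, 0 °C) gives 2-[hydroxy(4-methoxyphenyl)methyl]-4,5-dimethoxy-3,6-diphenylphenol F5. Ionic reduction (Et3SiH, TFA, CH2Cl2, 0 °C) removes the benzylic hydroxyl, and the fallback comes back to the route at 9.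

**Further compounds**

F1 | step 6 | 2-(2-hydroxy-4,5-dimethoxy-3,6-diphenylphenyl)-2-(4-methoxyphenyl)acetic acid (racemic) | COc1ccc(C(C(=O)O)c2c(O)c(-c3ccccc3)c(OC)c(OC)c2-c2ccccc2)cc1
F2 | step 9 | 5-hydroxy-4,7-diphenyl-3-[4-(triisopropylsilyloxy)phenyl]benzofuran-2,6-dione | CC(C)[Si](Oc1ccc(cc1)C1=C2C(c3ccccc3)=C(O)C(=O)C(c3ccccc3)=C2OC1=O)(C(C)C)C(C)C
F3 | step 9 | 5-methoxy-4,7-diphenyl-3-[4-(triisopropylsilyloxy)phenyl]benzofuran-2,6-dione | CC(C)[Si](Oc1ccc(cc1)C1=C2C(c3ccccc3)=C(OC)C(=O)C(c3ccccc3)=C2OC1=O)(C(C)C)C(C)C
F4 | step 4 | 2-hydroxy-4,5-dimethoxy-3,6-diphenylbenzaldehyde | O=Cc1c(O)c(-c2ccccc2)c(OC)c(OC)c1-c1ccccc1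
F5 | step 4 | 2-[hydroxy(4-methoxyphenyl)methyl]-4,5-dimethoxy-3,6-diphenylphenol (racemic) | COc1ccc(C(O)c2c(O)c(-c3ccccc3)c(OC)c(OC)c2-c2ccccc2)cc1
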